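**Plan**

- Retrosynthetic cuts, in order: the three phenolic O–CH2OMe bonds; O1–C8a of the pyranone; C2–C3 (Claisen); the C6–CH3 and C8–CH3 bonds (cross-coupling); C4–C4a (ring acylation).
- Enabling feature: O1 is bonded to C8a, which lies on the A ring ortho to the C4 carbonyl. A fluorine at C8a is therefore acyl-activated and can be displaced by the enol oxygen of an aryl 1,3-diketone.
- Forward: the fully substituted A-ring methyl ketone is built from a fluororesorcinol by acetylation, dibromination, MOM protection and double methylation. It is joined to the MOM-protected B-ring benzoate by Claisen condensation. The pyranone, the only ring formed, then closes through O1–C8a, and acid frees the three phenols.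
- Stereochemistry: the target has no stereocentre and no stereogenic double bond, so nothing has to be set or preserved.

Key step: step 7

Assumption: enolates, phenoxides and σ-complexes are treated as mechanistic species within a step, not as separate compounds; the 1,3-diketone is drawn in its diketo form although it should exist largely as the chelated enol.

**Route**

Step 1
Reactants: 1 5-fluororesorcinol (5-fluorobenzene-1,3-diol)
Product: 2 1-(2-fluoro-4,6-dihydroxyphenyl)ethanone
Conditions: AcOH, ZnCl2, 140 °C
Reagents that add atoms: acetic acid, CC(=O)O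
Why: Nencki-type Friedel–Crafts acylation enters ortho to one hydroxyl and para to the other, as in resorcinol itself; C4 and C6 of 1 are equivalent, so one ketone with fluorine ortho to the acetyl group should form, and any symmetrical isomer acylated between the hydroxyls should be removable by crystallisation.

Step 2
Reactants: 2 1-(2-fluoro-4,6-dihydroxyphenyl)ethanone
Product: 3 1-(3,5-dibromo-2-fluoro-4,6-dihydroxyphenyl)ethanone
Conditions: NBS (2.05 equiv), MeCN, 0 °C to rt
Reagents that add atoms: N-bromosuccinimide, O=C1CCC(=O)N1Br
Why: Electrophilic aromatic bromination; the two free ring positions are both ortho/para to the hydroxyls and are the only sites left, so exhaustive ring bromination needs no regiocontrol, and the phenol ring should react much faster than the acetyl enol.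

Step 3
Reactants: 3 1-(3,5-dibromo-2-fluoro-4,6-dihydroxyphenyl)ethanone
Product: 4 1-[3,5-dibromo-2-fluoro-4,6-bis(methoxymethoxy)phenyl]ethanone
Conditions: MOMCl (2.5 equiv), K2CO3, DMF, 0 °C to rt
Reagents that add atoms: chloromethyl methyl ether (MOMCl), COCCl
Why: Williamson-type O-alkylation of the two bromine-acidified phenoxides with the reactive α-chloro ether; carbonate is too weak to enolise the methyl ketone, so only the oxygens are capped.

Step 4
Reactants: 4 1-[3,5-dibromo-2-fluoro-4,6-bis(methoxymethoxy)phenyl]ethanone
Product: 5 1-[2-fluoro-4,6-bis(methoxymethoxy)-3,5-dimethylphenyl]ethanone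
Conditions: MeB(OH)2 (4 equiv), Pd(OAc)2 (5 mol %), SPhos (10 mol %), K3PO4, toluene/H2O, 100 °C
Reagents that add atoms: methylboronic acid, CB(O)O
Why: Double Suzuki–Miyaura methylation; a bulky electron-rich biarylphosphine is the standard choice for di-ortho-substituted aryl bromides with alkylboronic acids, and the C–F bond, the MOM ethers and the ketone should be inert under aqueous phosphate.

Step 5
Reactants: 6 methyl 3-hydroxy-4,5-dimethoxybenzoate
Product: 7 methyl 3,4-dimethoxy-5-(methoxymethoxy)benzoate
Conditions: MOMCl (1.3 equiv), K2CO3, acetone, rt to 50 °C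
Reagents that add atoms: chloromethyl methyl ether (MOMCl), COCCl
Why: Williamson-type MOM protection of the single phenol, so that no acidic OH quenches the enolate in step 6 and all three phenols carry the same acid-labile group.

Step 6
Reactants: 5 1-[2-fluoro-4,6-bis(methoxymethoxy)-3,5-dimethylphenyl]ethanone; 7 methyl 3,4-dimethoxy-5-(methoxymethoxy)benzoate
Product: 8 1-[2-fluoro-4,6-bis(methoxymethoxy)-3,5-dimethylphenyl]-3-[3,4-dimethoxy-5-(methoxymethoxy)phenyl]propane-1,3-dione
Conditions: LiHMDS (2.5 equiv), THF, −78 °C; then 7, −78 °C to rt; AcOH quench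
Reagents that add atoms: none
Why: Crossed Claisen condensation; the lithium enolate of the methyl ketone (its only enolisable site) adds to the non-enolisable benzoate, and deprotonation of the product diketone by the second equivalent of base drives the equilibrium.

Step 7
Reactants: 8 1-[2-fluoro-4,6-bis(methoxymethoxy)-3,5-dimethylphenyl]-3-[3,4-dimethoxy-5-(methoxymethoxy)phenyl]propane-1,3-dione
Product: 9 2-[3,4-dimethoxy-5-(methoxymethoxy)phenyl]-5,7-bis(methoxymethoxy)-6,8-dimethyl-4H-chromen-4-one
Conditions: Cs2CO3 (2 equiv), dry DMSO, 100 °C
Reagents that add atoms: none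
Why: Carbonate converts the 1,3-diketone into its enolate, whose oxygen on the B-ring side adds to the fluorine-bearing carbon (the future C8a) ortho to the aroyl carbonyl; the Meisenheimer adduct, with its charge delocalised into the C4 carbonyl, then expels fluoride (addition–elimination SNAr). The closest known reaction type is the base-mediated cyclisation of 1-(2-haloaryl)-1,3-diketones to chromones and flavones. The pyranone closes by a six-membered O-cyclisation onto an sp2 carbon (6-endo-trig with respect to the C8a=C4a bond that relays the charge to the carbonyl), and O1–C8a is the only skeletal bond formed. No stereocentre is created. The step needs O- rather than C-arylation and loss of fluoride rather than of the MOM ether on the other ortho position: attack by the central carbon or the proximal oxygen would require a four-membered ring, and fluoride is by far the better nucleofuge in the rate-limiting addition. The two MOM ethers are meta to the site of attack and cannot donate into it by resonance, which should keep the ring electrophilic enough despite the two methyl groups.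

Step 8
Reactants: 9 2-[3,4-dimethoxy-5-(methoxymethoxy)phenyl]-5,7-bis(methoxymethoxy)-6,8-dimethyl-4H-chromen-4-one
Product: 10 5,7,3'-trihydroxy-4',5'-dimethoxy-6,8-dimethylflavone
Conditions: HCl (cat., methanolic), MeOH/THF, 50 °C
Reagents that add atoms: none
Why: Acid-catalysed acetal exchange (methanolysis) should remove all three MOM ethers as dimethoxymethane, while the aryl methyl ethers and the flavone core are stable to methanolic HCl.

**Compound list**

1 | 5-fluororesorcinol (5-fluorobenzene-1,3-diol) | Oc1cc(O)cc(F)c1 | starting material
2 | 1-(2-fluoro-4,6-dihydroxyphenyl)ethanone | CC(=O)c1c(O)cc(O)cc1F | intermediate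
3 | 1-(3,5-dibromo-2-fluoro-4,6-dihydroxyphenyl)ethanone | CC(=O)c1c(O)c(Br)c(O)c(Br)c1F | intermediate
4 | 1-[3,5-dibromo-2-fluoro-4,6-bis(methoxymethoxy)phenyl]ethanone | CC(=O)c1c(OCOC)c(Br)c(OCOC)c(Br)c1F | intermediate
5 | 1-[2-fluoro-4,6-bis(methoxymethoxy)-3,5-dimethylphenyl]ethanone | CC(=O)c1c(OCOC)c(C)c(OCOC)c(C)c1F | intermediate
6 | methyl 3-hydroxy-4,5-dimethoxybenzoate | COC(=O)c1cc(O)c(OC)c(OC)c1 | starting material
7 | methyl 3,4-dimethoxy-5-(methoxymethoxy)benzoate | COCOc1cc(C(=O)OC)cc(OC)c1OC | intermediate
8 | 1-[2-fluoro-4,6-bis(methoxymethoxy)-3,5-dimethylphenyl]-3-[3,4-dimethoxy-5-(methoxymethoxy)phenyl]propane-1,3-dione | COCOc1c(C)c(OCOC)c(C)c(F)c1C(=O)CC(=O)c1cc(OC)c(OC)c(OCOC)c1 | intermediate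
9 | 2-[3,4-dimethoxy-5-(methoxymethoxy)phenyl]-5,7-bis(methoxymethoxy)-6,8-dimethyl-4H-chromen-4-one | O=c1cc(-c2cc(OC)c(OC)c(OCOC)c2)oc2c(C)c(OCOC)c(C)c(OCOC)c12 | intermediate
10 | 5,7,3'-trihydroxy-4',5'-dimethoxy-6,8-dimethylflavone | COc1cc(-c2cc(=O)c3c(O)c(C)c(O)c(C)c3o2)cc(O)c1OC | target

**Step count**

Total steps: 8. Longest linear sequence: 7 steps (steps 1, 2, 3, 4, 6, 7, 8 from 5-fluororesorcinol); step 5 is the one-step B-ring branch.

**Steps most likely to fail**

Step 7. Addition of the weakly nucleophilic diketonate oxygen to the fluorine-bearing carbon may be slow, because methyl groups sit ortho and para to the site of attack and the carbonyl is flanked by two ortho substituents. Retro-Claisen cleavage by adventitious hydroxide or thermal loss of MOM groups could then overtake ring closure. The fallback keeps the bromine atoms on the ring through the closure as inductive activators and methylates afterwards. It sets out from 4: Claisen condensation of its lithium enolate with 7 (LiHMDS, THF) would give 1-[3,5-dibromo-2-fluoro-4,6-bis(methoxymethoxy)phenyl]-3-[3,4-dimethoxy-5-(methoxymethoxy)phenyl]propane-1,3-dione F1. The bromines are meta to the acyl group and so not themselves activated, but they stabilise the σ-complex charge, so Cs2CO3 in DMSO at 60–80 °C should close F1 to 6,8-dibromo-2-[3,4-dimethoxy-5-(methoxymethoxy)phenyl]-5,7-bis(methoxymethoxy)-4H-chromen-4-one F2. Double Suzuki–Miyaura methylation of F2 (trimethylboroxine, Pd(dppf)Cl2, K2CO3, dioxane, 100 °C) would rejoin the route at 9.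

Step 4. Oxidative addition and transmetalation at the two di-ortho-substituted C–Br bonds may stall after the first methyl group, with protodebromination, and palladium enolate chemistry of the methyl ketone may interfere. The fallback avoids cross-coupling and uses three directed ortho-lithiations. It sets out from 1: MOMCl/K2CO3 would give 1-fluoro-3,5-bis(methoxymethoxy)benzene F3. n-BuLi in Et2O, where chelation by both MOM ethers should direct metalation between them, followed by MeI would give 5-fluoro-1,3-bis(methoxymethoxy)-2-methylbenzene F4. A second lithiation at one of the two equivalent fluorine-adjacent positions (n-BuLi, THF, −78 °C, kept cold to avoid aryne formation) and MeI would give 1-fluoro-3,5-bis(methoxymethoxy)-2,4-dimethylbenzene F5. Lithiation of the last ring position (s-BuLi, THF, −78 °C) and acylation with N-methoxy-N-methylacetamide would rejoin the route at 5.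

Step 6. Acyl transfer from the electron-rich benzoate to the hindered enolate may be incomplete, with proton exchange returning ketone, or the diketonate may begin to cyclise under the basic conditions and give mixtures. The fallback replaces the Claisen condensation by aldol addition and oxidation. It sets out from 7 and 5: LiAlH4 reduction of 7 would give [3,4-dimethoxy-5-(methoxymethoxy)phenyl]methanol F6, and MnO2 oxidation would give 3,4-dimethoxy-5-(methoxymethoxy)benzaldehyde F7. Addition of the LDA-derived enolate of 5 to F7 at −78 °C would give racemic 1-[2-fluoro-4,6-bis(methoxymethoxy)-3,5-dimethylphenyl]-3-hydroxy-3-[3,4-dimethoxy-5-(methoxymethoxy)phenyl]propan-1-one F8, whose stereocentre is removed in the next operation. Dess–Martin oxidation of F8 would rejoin the route at 8.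

**Further compounds**

F1 | step 7 | 1-[3,5-dibromo-2-fluoro-4,6-bis(methoxymethoxy)phenyl]-3-[3,4-dimethoxy-5-(methoxymethoxy)phenyl]propane-1,3-dione | COCOc1c(Br)c(OCOC)c(Br)c(F)c1C(=O)CC(=O)c1cc(OC)c(OC)c(OCOC)c1
F2 | step 7 | 6,8-dibromo-2-[3,4-dimethoxy-5-(methoxymethoxy)phenyl]-5,7-bis(methoxymethoxy)-4H-chromen-4-one | O=c1cc(-c2cc(OC)c(OC)c(OCOC)c2)oc2c(Br)c(OCOC)c(Br)c(OCOC)c12
F3 | step 4 | 1-fluoro-3,5-bis(methoxymethoxy)benzene | COCOc1cc(F)cc(OCOC)c1
F4 | step 4 | 5-fluoro-1,3-bis(methoxymethoxy)-2-methylbenzene | COCOc1cc(F)cc(OCOC)c1C
F5 | step 4 | 1-fluoro-3,5-bis(methoxymethoxy)-2,4-dimethylbenzene | COCOc1cc(F)c(C)c(OCOC)c1C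
F6 | step 6 | [3,4-dimethoxy-5-(methoxymethoxy)phenyl]methanol | COCOc1cc(CO)cc(OC)c1OC
F7 | step 6 | 3,4-dimethoxy-5-(methoxymethoxy)benzaldehyde | COCOc1cc(C=O)cc(OC)c1OC
F8 | step 6 | 1-[2-fluoro-4,6-bis(methoxymethoxy)-3,5-dimethylphenyl]-3-hydroxy-3-[3,4-dimethoxy-5-(methoxymethoxy)phenyl]propan-1-one (racemic) | COCOc1c(C)c(OCOC)c(C)c(F)c1C(=O)CC(O)c1cc(OC)c(OC)c(OCOC)c1
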